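**Retrosynthetic overview**

1. The target is a resorcinol benzaldehyde C-benzylated by a Δ1(10)-decalin (drimane numbering: C3–OH, C4 gem-dimethyl, C5–H, C8–Me, quaternary C9, benzylic C11). The formyl group (directed lithiation) and the free phenols (MOM removal) come last, after removal of a C7 carbonyl.
2. Key disconnection C5–C6: ring B is closed last by a Claisen rearrangement of the bicyclic allyl vinyl ether C6=C7–O–C1–C10=C5, made from a δ-lactone C7(=O)–O–C1 that is not in the target and acts as a temporary tether. The enabling feature is that C5 is the ring-fusion CH allylic to the ring A alkene C10=C1, so C7–C6–C5–C10=C1 is a γ,δ-unsaturated ketone once C7 carries oxygen.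
3. Ring A (C1–C5, C10) comes from a Robinson annulation (C1 vinyl ketone plus isobutyraldehyde as C4/C5), dehydrogenation, asymmetric β-borylation/oxidation (C3–OH) and hydroxyl-directed anti reduction (C1–OH, the stereochemical relay to C5).
4. C8 and C9 are set on a temporary cyclopentanone (ring atoms C7, C8, C9, C10, C1) by copper-catalysed asymmetric methyl addition and enolate methylation; ozonolysis of its kinetic silyl enol ether cuts C7–C1 into ester and aldehyde; the aryl unit enters by a benzylic Negishi coupling.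
5. Order of ring formation: arene (bought) → temporary cyclopentanone (bought, then substituted) → ring A (step 10) → temporary δ-lactone/oxane (step 14) → ring B (step 16).

Key step: step 16

Remark on the chemistry: atom labels C1–C11 are the drimane positions of the target as listed above (C6/C7 are the ring B methylenes); Ar = 2,6-bis(methoxymethoxy)-4-[(methoxymethoxy)methyl]phenyl; 3-bromocyclopent-2-en-1-one is assumed to be a catalogue compound.

**Route**

Step 1
Reactants: 1 3,5-dihydroxybenzyl alcohol
Product: 2 1,3-bis(methoxymethoxy)-5-[(methoxymethoxy)methyl]benzene (ArH)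
Conditions: NaH, MOMCl, DMF, 0 → 23 °C
Reagents that add atoms: chloromethyl methyl ether (MOMCl) COCCl
Why: Williamson-type O-alkylation of the two phenoxides and the benzylic alkoxide installs three base-stable methoxymethyl acetals that later direct both ring lithiations.

Step 2
Reactants: 2 1,3-bis(methoxymethoxy)-5-[(methoxymethoxy)methyl]benzene
Product: 4 [2,6-bis(methoxymethoxy)-4-[(methoxymethoxy)methyl]phenyl]methanol (ArCH2OH), via aryllithium 3 (not isolated)
Conditions: n-BuLi, THF, 0 °C; (CH2O)n, −78 → 23 °C; H2O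
Reagents that add atoms: formaldehyde (from paraformaldehyde) C=O
Why: Directed ortho-metalation removes the ring proton flanked by the two OMOM groups, the most acidic one, and the aryllithium is hydroxymethylated by formaldehyde.

Step 3
Reactants: 4 ArCH2OH
Product: 6 2-(chloromethyl)-1,3-bis(methoxymethoxy)-5-[(methoxymethoxy)methyl]benzene (ArCH2Cl), via mesylate 5 (not isolated)
Conditions: MsCl, Et3N, CH2Cl2, 0 °C; then LiCl, THF, 23 °C
Reagents that add atoms: lithium chloride [Li+].[Cl-]
Why: Sulfonylation followed by SN2 displacement by chloride at the activated benzylic carbon gives the chloride under basic conditions that the acetals tolerate.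

Step 4
Reactants: 6 ArCH2Cl, 7 3-bromocyclopent-2-en-1-one
Product: 9 3-(ArCH2)cyclopent-2-en-1-one, via benzylic zinc chloride 8 (not isolated)
Conditions: Zn dust, LiCl, THF, 23 °C; then 7, Pd(PPh3)4 (3 mol %), THF, 23 → 50 °C
Reagents that add atoms: none
Why: LiCl-assisted zinc insertion and Negishi cross-coupling join C11 to the future C9, because zerovalent palladium inserts into the vinylic C–Br bond much faster than the soft zinc reagent adds in a conjugate sense.

Step 5
Reactants: 9 3-(ArCH2)cyclopent-2-en-1-one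
Product: 11 (2S,3S)-2,3-dimethyl-3-(ArCH2)cyclopentan-1-one, via aluminium enolate 10 (not isolated)
Conditions: Me3Al, Cu(O2C-2-C4H3S) (5 mol %), chiral phosphoramidite L* (10 mol %, enantiomer giving 3S), Et2O, −30 °C; then MeLi, DMPU/THF, MeI, −30 → 0 °C
Reagents that add atoms: trimethylaluminium C[Al](C)C; iodomethane CI
Why: Copper-catalysed asymmetric conjugate addition of methyl to the β,β-disubstituted cyclopentenone sets the quaternary C9 under ligand control, and the regiodefined enolate, activated as its lithium aluminate, should be C-methylated at C8 anti to the larger arylmethyl group (enolate alkylation).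

Step 6
Reactants: 11 (2S,3S)-2,3-dimethyl-3-(ArCH2)cyclopentan-1-one
Product: 13 trimethyl{[(4S,5S)-4,5-dimethyl-4-(ArCH2)cyclopent-1-en-1-yl]oxy}silane, via lithium enolate 12 (not isolated)
Conditions: LiN(iPr)2, THF, −78 °C; TMSCl, Et3N, −78 → 0 °C
Reagents that add atoms: chlorotrimethylsilane C[Si](C)(C)Cl
Why: Kinetic deprotonation takes a proton from the unhindered C1 methylene and not from the C8 methine beside the quaternary carbon, and O-silylation fixes this regiochemistry (kinetic silyl enol ether formation).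

Step 7
Reactants: 13 silyl enol ether
Product: 15 methyl (2S,3R)-2,3-dimethyl-3-(ArCH2)-5-oxopentanoate, via acid aldehyde 14 (not isolated)
Conditions: O3, CH2Cl2/MeOH (5:1), −78 °C; Me2S, −78 → 23 °C; then TMSCHN2, PhMe/MeOH, 0 °C
Reagents that add atoms: ozone [O-][O+]=O; (trimethylsilyl)diazomethane C[Si](C)(C)C=[N+]=[N-]
Why: Ozonolysis of the silyl enol ether cuts the temporary C7–C1 bond into an acid (C7) and an aldehyde (C1) that differ in oxidation level, and diazomethane-type esterification then masks the acid without touching a stereocentre.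

Step 8
Reactants: 15 ester aldehyde
Product: 16 methyl (2S,3R)-5-hydroxy-2,3-dimethyl-3-(ArCH2)hept-6-enoate (both C5 epimers)
Conditions: CH2=CHMgBr, THF, −78 °C; H2O
Reagents that add atoms: vinylmagnesium bromide C=C[Mg]Br
Why: Grignard 1,2-addition occurs at the aldehyde, which at −78 °C is far more reactive than the α-branched ester beside the quaternary carbon; the new carbinol centre is removed in step 9 and needs no control.

Step 9
Reactants: 16 allylic alcohol
Product: 17 methyl (2S,3R)-2,3-dimethyl-3-(ArCH2)-5-oxohept-6-enoate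
Conditions: Dess–Martin periodinane, CH2Cl2, 0 → 23 °C
Reagents that add atoms: none
Why: Dess–Martin oxidation of the allylic alcohol gives the vinyl ketone under neutral conditions that leave the acetals and the C8 centre alone.

Step 10
Reactants: 17 vinyl ketone, 18 isobutyraldehyde
Product: 20 methyl (2S,3S)-4-Ar-3-(3,3-dimethyl-6-oxocyclohex-1-en-1-yl)-2,3-dimethylbutanoate, via keto aldehyde 19 (not isolated)
Conditions: pyrrolidine (20 mol %), AcOH (20 mol %), PhMe, 23 °C; then 4 Å MS, 80 °C
Reagents that add atoms: none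
Why: Robinson annulation: enamine-mediated Michael addition of isobutyraldehyde (future C4 and C5) to the vinyl ketone and intramolecular aldol condensation, in which only C10 can reach the non-enolisable aldehyde in a six-membered closure, form ring A as a 2-substituted 4,4-dimethylcyclohexenone without a new stereocentre.

Step 11
Reactants: 20 cyclohexenone
Product: 22 methyl (2S,3S)-4-Ar-3-(3,3-dimethyl-6-oxocyclohexa-1,4-dien-1-yl)-2,3-dimethylbutanoate, via lithium dienolate 21 (not isolated)
Conditions: LiN(iPr)2, THF, −78 °C; then PhS(Cl)=NtBu, −78 → 23 °C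
Reagents that add atoms: none
Why: α′-Deprotonation (C2 is the only enolisable position of the enone) and sulfinimidoyl chloride dehydrogenation through a sulfilimine syn-elimination give the cross-conjugated dienone, which cannot aromatise because C4 is quaternary.

Step 12
Reactants: 22 dienone
Product: 24 methyl (2S,3S)-4-Ar-3-[(4R)-4-hydroxy-3,3-dimethyl-6-oxocyclohex-1-en-1-yl]-2,3-dimethylbutanoate, via boronate 23 (not isolated)
Conditions: B2pin2, CuCl (5 mol %), NaOtBu (10 mol %), chiral bisphosphine L* (Josiphos type, 6 mol %), MeOH, THF, 23 °C; then NaBO3·4H2O, THF/H2O, 0 → 23 °C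
Reagents that add atoms: sodium perborate [Na+].[O-]OB=O
Why: Copper-catalysed asymmetric conjugate borylation should occur at the α-unsubstituted enone (C3) and not at the α-substituted one (C5), the ligand choosing the face so that stereoretentive oxidation of the C–B bond gives the (3R)-hydroxyl of the target.

Step 13
Reactants: 24 β-hydroxy enone
Product: 25 methyl (2S,3S)-4-Ar-3-[(4R,6R)-4,6-dihydroxy-3,3-dimethylcyclohex-1-en-1-yl]-2,3-dimethylbutanoate
Conditions: Me4NBH(OAc)3, MeCN/AcOH (1:1), −30 °C
Reagents that add atoms: none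
Why: Evans–Saksena reduction: the C3 hydroxyl exchanges onto boron and delivers hydride intramolecularly to the same face of the C1 carbonyl, so the 1,3-anti diol with the C1 hydroxyl on the β face is expected from 1,2-reduction of the enone.

Step 14
Reactants: 25 diol ester
Product: 26 (3S,4S,7R,8aR)-4-(ArCH2)-7-hydroxy-3,4,6,6-tetramethyl-3,4,6,7,8,8a-hexahydro-2H-chromen-2-one
Conditions: Bu2SnO (10 mol %), PhMe, 100 °C
Reagents that add atoms: none
Why: Tin-oxide-catalysed transesterification (lactonisation) closes the δ-lactone between C7 and the allylic C1 oxygen, the only hydroxyl that can reach the ester in a six-membered ring, with retention at C1.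

Step 15
Reactants: 26 δ-lactone
Product: 27 (3S,4S,7R,8aR)-4-(ArCH2)-3,4,6,6-tetramethyl-2-methylidene-3,4,6,7,8,8a-hexahydro-2H-chromen-7-ol
Conditions: Cp2TiMe2 (4 equiv), PhMe, 70 °C, dark; filtration through basic alumina
Reagents that add atoms: dimethyltitanocene C[Ti](C)(C1C=CC=C1)C1C=CC=C1
Why: Petasis methylenation (carbonyl olefination by the titanium methylidene through an oxatitanacyclobutane) turns the lactone carbonyl into the exocyclic enol ether and so brings in C6 under non-acidic conditions, the free hydroxyl being held as a titanium alkoxide by the excess reagent.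

Step 16
Reactants: 27 cyclic allyl vinyl ether
Product: 28 (1S,2S,4aR,6R)-1-(ArCH2)-6-hydroxy-1,2,5,5-tetramethyl-1,4,4a,5,6,7-hexahydronaphthalen-3(2H)-one (C7 ketone of the decalin; 3R,5R,8S,9S in drimane numbering)
Conditions: PhMe (0.01 M), K2CO3 (solid, trace), 190 °C, sealed silylated tube
Reagents that add atoms: none
Why: On heating, the allyl vinyl ether C6=C7–O–C1–C10=C5 should undergo a concerted [3,3]-sigmatropic (Claisen) rearrangement in which the C1–O bond breaks while C6 bonds to C5, the alkene moving from C10=C5 to C10=C1 and C7 becoming the ring B ketone. The closest known reaction type is the thermal Claisen carbocyclisation of 2-methylidene oxacycles made by lactone methylenation, together with the boat-type rearrangements of 2-alkenyl-3,4-dihydro-2H-pyrans and of lactone silyl ketene acetals, which share the bicyclo[2.2.2]octane-like transition state imposed here by the C8–C9 bridge between C7 and C10. Ring B (C5–C6–C7–C8–C9–C10) closes pericyclically by joining the two exocyclic termini C6 and C5 across the oxane, which opens in the same event (six-membered oxacycle to six-membered carbocycle). The new stereocentre C5 is set by suprafacial 1,3-chirality transfer from C1, since C6 can only arrive on the β face of ring A from which the oxygen leaves, which gives the 5α-hydrogen cis to the C9 methyl. The step needs regioselectivity between C5 and C1 (both would be six-ring closures in an ionic or metal-mediated alternative), and the concerted pathway secures it because it cannot deliver C6 to C1 and reaches the neopentyl C5 intramolecularly. Acid-free glassware and solid carbonate keep the exocyclic enol ether from migrating into the ring and the C8 centre from epimerising.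

Step 17
Reactants: 28 ring B ketone
Product: 30 (2R,4aR,5S,6R)-5-(ArCH2)-1,1,5,6-tetramethyl-1,2,3,4a,5,6,7,8-octahydronaphthalen-2-ol (3R,5R,8R,9S in drimane numbering), via hydrazone 29 (not isolated)
Conditions: N2H4·H2O, EtOH, 80 °C; then KOtBu, DMSO, 23 °C
Reagents that add atoms: none
Why: Wolff–Kishner reduction in its room-temperature variant removes the C7 carbonyl through the preformed hydrazone and loss of N2, conditions to which the acetals and the isolated alkene are inert and which should not enolise C8.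

Step 18
Reactants: 30 deoxygenated decalin
Product: 32 2,4-bis(methoxymethoxy)-6-[(methoxymethoxy)methyl]-3-{[(1S,2R,4aR,6R)-6-hydroxy-1,2,5,5-tetramethyl-1,2,3,4,4a,5,6,7-octahydronaphthalen-1-yl]methyl}benzaldehyde, via dilithio species 31 (not isolated)
Conditions: n-BuLi (2.5 equiv), TMEDA, THF, −20 → 0 °C; DMF, −78 → 0 °C; H2O
Reagents that add atoms: N,N-dimethylformamide CN(C)C=O
Why: Directed ortho-metalation: after deprotonation of the hydroxyl, the second equivalent of base lithiates the ring position between OMOM and CH2OMOM (the two free positions are equivalent by symmetry), and formylation with DMF gives the aldehyde.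

Step 19
Reactants: 32 tris-MOM aldehyde
Product: 33 2,4-dihydroxy-3-{[(1S,2R,4aR,6R)-6-hydroxy-1,2,5,5-tetramethyl-1,2,3,4,4a,5,6,7-octahydronaphthalen-1-yl]methyl}-6-(hydroxymethyl)benzaldehyde (target)
Conditions: 3 M HCl aq/THF (1:3), 40 °C
Reagents that add atoms: none
Why: Acid-catalysed acetal hydrolysis removes the three MOM groups, mild aqueous acid being chosen so that the trisubstituted C10=C1 alkene is not protonated and cannot be captured by the neighbouring phenol.

**Compound list**

1 | 3,5-dihydroxybenzyl alcohol | OCc1cc(O)cc(O)c1 | starting material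
2 | 1,3-bis(methoxymethoxy)-5-[(methoxymethoxy)methyl]benzene (ArH) | COCOCc1cc(OCOC)cc(OCOC)c1 | intermediate
3 | aryllithium ArLi (2-lithio derivative of 2, not isolated) | [Li]c1c(OCOC)cc(COCOC)cc1OCOC | intermediate
4 | [2,6-bis(methoxymethoxy)-4-[(methoxymethoxy)methyl]phenyl]methanol (ArCH2OH) | OCc1c(OCOC)cc(COCOC)cc1OCOC | intermediate
5 | methanesulfonate of 4 (ArCH2OMs, not isolated) | CS(=O)(=O)OCc1c(OCOC)cc(COCOC)cc1OCOC | intermediate
6 | 2-(chloromethyl)-1,3-bis(methoxymethoxy)-5-[(methoxymethoxy)methyl]benzene (ArCH2Cl) | ClCc1c(OCOC)cc(COCOC)cc1OCOC | intermediate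
7 | 3-bromocyclopent-2-en-1-one | O=C1CCC(Br)=C1 | starting material
8 | benzylic zinc chloride ArCH2ZnCl (not isolated) | Cl[Zn]Cc1c(OCOC)cc(COCOC)cc1OCOC | intermediate
9 | 3-(ArCH2)cyclopent-2-en-1-one | O=C1CCC(Cc2c(OCOC)cc(COCOC)cc2OCOC)=C1 | intermediate
10 | dimethylaluminium enolate (C1=C2) of (S)-3-methyl-3-(ArCH2)cyclopentanone (not isolated) | C[Al](C)OC1=C[C@](C)(Cc2c(OCOC)cc(COCOC)cc2OCOC)CC1 | intermediate
11 | (2S,3S)-2,3-dimethyl-3-(ArCH2)cyclopentan-1-one | C[C@@H]1C(=O)CC[C@@]1(C)Cc1c(OCOC)cc(COCOC)cc1OCOC | intermediate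
12 | kinetic lithium enolate (C1=C5) of 11 (not isolated) | C[C@@H]1C(O[Li])=CC[C@@]1(C)Cc1c(OCOC)cc(COCOC)cc1OCOC | intermediate
13 | trimethyl{[(4S,5S)-4,5-dimethyl-4-(ArCH2)cyclopent-1-en-1-yl]oxy}silane | C[C@@H]1C(O[Si](C)(C)C)=CC[C@@]1(C)Cc1c(OCOC)cc(COCOC)cc1OCOC | intermediate
14 | (2S,3R)-2,3-dimethyl-3-(ArCH2)-5-oxopentanoic acid (not isolated) | C[C@@H]([C@](C)(Cc1c(OCOC)cc(COCOC)cc1OCOC)CC=O)C(=O)O | intermediate
15 | methyl (2S,3R)-2,3-dimethyl-3-(ArCH2)-5-oxopentanoate | C[C@@H]([C@](C)(Cc1c(OCOC)cc(COCOC)cc1OCOC)CC=O)C(=O)OC | intermediate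
16 | methyl (2S,3R)-5-hydroxy-2,3-dimethyl-3-(ArCH2)hept-6-enoate (C5 epimers) | C[C@@H]([C@](C)(Cc1c(OCOC)cc(COCOC)cc1OCOC)CC(O)C=C)C(=O)OC | intermediate
17 | methyl (2S,3R)-2,3-dimethyl-3-(ArCH2)-5-oxohept-6-enoate | C[C@@H]([C@](C)(Cc1c(OCOC)cc(COCOC)cc1OCOC)CC(=O)C=C)C(=O)OC | intermediate
18 | isobutyraldehyde (2-methylpropanal) | CC(C)C=O | starting material
19 | methyl (2S,3R)-2,3,8,8-tetramethyl-3-(ArCH2)-5,9-dioxononanoate (not isolated) | C[C@@H]([C@](C)(Cc1c(OCOC)cc(COCOC)cc1OCOC)CC(=O)CCC(C)(C)C=O)C(=O)OC | intermediate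
20 | methyl (2S,3S)-4-Ar-3-(3,3-dimethyl-6-oxocyclohex-1-en-1-yl)-2,3-dimethylbutanoate | C[C@@H]([C@](C)(Cc1c(OCOC)cc(COCOC)cc1OCOC)C1=CC(C)(C)CCC1=O)C(=O)OC | intermediate
21 | lithium cross-conjugated dienolate of 20 (not isolated) | C[C@@H]([C@](C)(Cc1c(OCOC)cc(COCOC)cc1OCOC)C1=CC(C)(C)CC=C1O[Li])C(=O)OC | intermediate
22 | methyl (2S,3S)-4-Ar-3-(3,3-dimethyl-6-oxocyclohexa-1,4-dien-1-yl)-2,3-dimethylbutanoate | C[C@@H]([C@](C)(Cc1c(OCOC)cc(COCOC)cc1OCOC)C1=CC(C)(C)C=CC1=O)C(=O)OC | intermediate
23 | methyl (2S,3S)-4-Ar-3-[(4R)-3,3-dimethyl-6-oxo-4-(4,4,5,5-tetramethyl-1,3,2-dioxaborolan-2-yl)cyclohex-1-en-1-yl]-2,3-dimethylbutanoate (not isolated) | C[C@@H]([C@](C)(Cc1c(OCOC)cc(COCOC)cc1OCOC)C1=CC(C)(C)[C@H](B2OC(C)(C)C(C)(C)O2)CC1=O)C(=O)OC | intermediate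
24 | methyl (2S,3S)-4-Ar-3-[(4R)-4-hydroxy-3,3-dimethyl-6-oxocyclohex-1-en-1-yl]-2,3-dimethylbutanoate | C[C@@H]([C@](C)(Cc1c(OCOC)cc(COCOC)cc1OCOC)C1=CC(C)(C)[C@H](O)CC1=O)C(=O)OC | intermediate
25 | methyl (2S,3S)-4-Ar-3-[(4R,6R)-4,6-dihydroxy-3,3-dimethylcyclohex-1-en-1-yl]-2,3-dimethylbutanoate | C[C@@H]([C@](C)(Cc1c(OCOC)cc(COCOC)cc1OCOC)C1=CC(C)(C)[C@H](O)C[C@H]1O)C(=O)OC | intermediate
26 | (3S,4S,7R,8aR)-4-(ArCH2)-7-hydroxy-3,4,6,6-tetramethyl-3,4,6,7,8,8a-hexahydro-2H-chromen-2-one | C[C@@H]1C(=O)O[C@@H]2C[C@@H](O)C(C)(C)C=C2[C@@]1(C)Cc1c(OCOC)cc(COCOC)cc1OCOC | intermediate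
27 | (3S,4S,7R,8aR)-4-(ArCH2)-3,4,6,6-tetramethyl-2-methylidene-3,4,6,7,8,8a-hexahydro-2H-chromen-7-ol | C[C@@H]1C(=C)O[C@@H]2C[C@@H](O)C(C)(C)C=C2[C@@]1(C)Cc1c(OCOC)cc(COCOC)cc1OCOC | intermediate
28 | (1S,2S,4aR,6R)-1-(ArCH2)-6-hydroxy-1,2,5,5-tetramethyl-1,4,4a,5,6,7-hexahydronaphthalen-3(2H)-one | C[C@@H]1C(=O)C[C@@H]2C(=CC[C@@H](O)C2(C)C)[C@@]1(C)Cc1c(OCOC)cc(COCOC)cc1OCOC | intermediate
29 | hydrazone of 28 at C7 (not isolated) | C[C@@H]1C(=NN)C[C@@H]2C(=CC[C@@H](O)C2(C)C)[C@@]1(C)Cc1c(OCOC)cc(COCOC)cc1OCOC | intermediate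
30 | (2R,4aR,5S,6R)-5-(ArCH2)-1,1,5,6-tetramethyl-1,2,3,4a,5,6,7,8-octahydronaphthalen-2-ol | C[C@@H]1CC[C@@H]2C(=CC[C@@H](O)C2(C)C)[C@@]1(C)Cc1c(OCOC)cc(COCOC)cc1OCOC | intermediate
31 | lithium alkoxide of 30 lithiated at the ring position between OMOM and CH2OMOM (not isolated) | C[C@@H]1CC[C@@H]2C(=CC[C@@H](O[Li])C2(C)C)[C@@]1(C)Cc1c(OCOC)cc(COCOC)c([Li])c1OCOC | intermediate
32 | tris-MOM ether of the target (two phenols and the benzylic alcohol protected) | C[C@@H]1CC[C@@H]2C(=CC[C@@H](O)C2(C)C)[C@@]1(C)Cc1c(OCOC)cc(COCOC)c(C=O)c1OCOC | intermediate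
33 | 2,4-dihydroxy-3-{[(1S,2R,4aR,6R)-6-hydroxy-1,2,5,5-tetramethyl-1,2,3,4,4a,5,6,7-octahydronaphthalen-1-yl]methyl}-6-(hydroxymethyl)benzaldehyde | C[C@@H]1CC[C@@H]2C(=CC[C@@H](O)C2(C)C)[C@@]1(C)Cc1c(O)cc(CO)c(C=O)c1O | target

**Step count and risks**

Total step count: 19. Longest linear sequence: 19 steps (from 1).

Steps most likely to fail:

Step 16 (thermal Claisen ring closure). At the temperature that the boat-shaped transition state needs, the exocyclic enol ether may migrate into the ring, or the allylic C1–O bond may ionise and recombine at C1, so material is lost or ends in the C1-linked isomer. The fallback sets out from diol 25 and by-passes 26 and 27. Johnson–Claisen rearrangement of the allylic C1 hydroxyl (MeC(OEt)3, EtCO2H cat., 140 °C) should bring a two-carbon ester unit (C6 plus a carboxyl carbon) to the β face of C5 with the same 1,3-chirality transfer and give the diester F1. Dieckmann condensation (KOtBu, THF, 0 → 23 °C), in which the C6 ester enolate attacks the C7 methyl ester, would then close ring B as the β-keto ester F2. Krapcho dealkoxycarbonylation (LiCl, wet DMSO, 150 °C) comes back to the route at ketone 28.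

Step 12 (asymmetric conjugate borylation). The catalyst may discriminate poorly between the two enone units or between the two faces of C3, and the β-hydroxy ketone may lose water again during the oxidative work-up. The fallback sets out from dienone 22. Chemoselective nucleophilic (Weitz–Scheffer) epoxidation of the α-unsubstituted enone (t-BuOOH, KOH, chiral cinchona-derived ammonium phase-transfer catalyst, PhMe, 0 °C) should give the epoxy enone F3. Reductive opening of its Cα–O bond (SmI2, THF/MeOH, −90 °C) would leave the C3 hydroxyl and come back to the route at β-hydroxy enone 24.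

Step 18 (late directed lithiation and formylation). The base may deprotonate the benzylic CH2OMOM position instead (followed by Wittig-type rearrangement), or ring lithiation may stall because of aggregation with the C3 alkoxide. The fallback sets out from 30. Hydrolysis of the acetals under the conditions of step 19 would give the tetraol F4. Magnesium-phenoxide-directed ortho-formylation (MgCl2, Et3N, paraformaldehyde, MeCN, reflux; Casnati–Skattebøl reaction), which has only one kind of free ortho position to choose, would then give the target 33 directly.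

**Further compounds**

F1 | step 16 | methyl (2S,3S)-4-Ar-3-[(4R,6R)-6-(2-ethoxy-2-oxoethyl)-4-hydroxy-5,5-dimethylcyclohex-1-en-1-yl]-2,3-dimethylbutanoate | C[C@@H]([C@](C)(Cc1c(OCOC)cc(COCOC)cc1OCOC)C1=CC[C@@H](O)C(C)(C)[C@@H]1CC(=O)OCC)C(=O)OC
F2 | step 16 | ethyl ester of the C6 carboxylic acid of ketone 28 (β-keto ester, C6 epimers and enol) | C[C@@H]1C(=O)C(C(=O)OCC)[C@@H]2C(=CC[C@@H](O)C2(C)C)[C@@]1(C)Cc1c(OCOC)cc(COCOC)cc1OCOC
F3 | step 12 | α-face C2–C3 epoxide of dienone 22 (methyl (2S,3S)-4-Ar-3-(4,5-epoxy-3,3-dimethyl-6-oxocyclohex-1-en-1-yl)-2,3-dimethylbutanoate) | C[C@@H]([C@](C)(Cc1c(OCOC)cc(COCOC)cc1OCOC)C1=CC(C)(C)[C@@H]2O[C@@H]2C1=O)C(=O)OC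
F4 | step 18 | 2-{[(1S,2R,4aR,6R)-6-hydroxy-1,2,5,5-tetramethyl-1,2,3,4,4a,5,6,7-octahydronaphthalen-1-yl]methyl}-5-(hydroxymethyl)benzene-1,3-diol | C[C@@H]1CC[C@@H]2C(=CC[C@@H](O)C2(C)C)[C@@]1(C)Cc1c(O)cc(CO)cc1O
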